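The readings stem from a simulated flask for substances that don't exist; the scatter is artificial.

**Blue run.** The blue run was all I had when you asked for a quick number and offered your hunch that the lightest charge leads.

| flask | solid substrate | remark | time |
|---|---|---|---|
| blue | 2.2 M | run made earlier |  |
| north-west | 1.0 M |  | 3.0 min |
| east | 1.2 M |  | 3.0 min |
| west | 0.60 M |  | 3.0 min |
| south | 0.50 M |  | 3.0 min |
| north-east | 2.0 M |  | 3.0 min |
| south-west | 3.0 M |  | 3.0 min |

blue run (percent of the solid substrate charged)

| time / s | target / % |
|---|---|
| 10.0 | 1 |
| 25.0 | 5 |
| 50.0 | 5 |
| 80.0 | 9 |
| 120 | 16 |

(each reading ± 1.5 percentage points)

- at the start none of the solid substrate is in solution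
- what has only dissolved of solid substrate counts as not reacted
- a reading or a percentage of target counts all its forms, free or not

- ranking by amount of target, in percent of the solid substrate charged, from high to low, at 3.0 min (north-west / east / west / south / north-east / south-west)
- the same order at 12 min (north-west / east / west / south / north-east / south-west)
- the amount of target, in percent of the solid substrate charged of the flask you put first, at 3.0 min
- the amount of target, in percent of the solid substrate charged of the flask you put last, at 3.0 min

**Flat output.** Its readings lay near a straight line through zero, each good to 1.5 percentage points. From the last, 16% of 2.2 M at 120 s, I read 0.00293 M s⁻¹. This molar amount of target formed per second while solid stands I called the flat output, a zero-order rate. A constant rate integrates to output times time, so percent of charge = flat output × time / charge, as long as solid lasts.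

**My reckoning.** Over 3.0 min the output came to 0.527 M. That gave south-west 17.6% and west 88.0%. For south the amount is more than its charge of 0.50 M, so the rule stopped there and I could not rank south against west. At 12 min the output came to 2.11 M, less than the 3.0 M of south-west, which reckoned 70.3%.

**The forecast.** It said “percent conversion varies inversely with charge” and gave south > west > north-west > east > north-east > south-west at 3.0 min and south > west > north-west > east > north-east > south-west at 12 min, with 78% first and 17% last. For south-west my reckoning gave 17.6% against its 17%.

**The flasks.** They ranked west > south > north-west > east > north-east > south-west at 3.0 min and south-west > north-east > east > north-west > west > south at 12 min, with west at 70.4% and south-west at 20.2%.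

    solid substrate ⇌ starting material, rate k1*(cs1 - [starting material]) while solid is left; crystals form when [starting material] > cs1 (solubility = 0.810 M, k = 0.00620 s⁻¹)
    starting material ⇌ isomer of the product (K = 2.70, k = 0.00910 s⁻¹)
    crystals ⇌ target, rate k3*(cs3 - [target]) while solid is left; crystals form when [target] > cs3 (solubility = 23.0 mM, k = 0.710 s⁻¹)
    starting material ⇌ target (K = 0.420, k = 0.390 s⁻¹)
    target ⇌ isomer of the product (k = 0.0250 s⁻¹)

**Second use.** South-west at 3.0 min still held 72.6% of solid substrate. Read from its 20.2%, the flat output of south-west over that time was 0.00337 M s⁻¹, more than the 0.00293 M s⁻¹ read from the blue run. Carried to north-east, that output reckoned 30.3%, and north-east stood at 30.3% after 3.00 min.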